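The cyclohexene ring is cut at the bond between its quaternary carbon C1 and the indolyl-bearing C6, which is allylic to the C4(Me)=C5 alkene: with the styryl carbon on C1 read as a carboxyl, this is the γ,δ-unsaturated acid pattern of an ester-enolate Claisen rearrangement. Tying acid and allylic alcohol into a δ-lactone, (6S)-3,6-dimethyl-6-[(Z)-2-arylvinyl]oxan-2-one, lets its silyl ketene acetal form C1–C6, break the tertiary C4–O bond and set both stereocentres in one boat-shaped [3,3] shift. The ketene acetal is made as the TBS instead of the TMS ether to survive the heating, and its carbinol centre comes from a Sharpless epoxidation.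

Key step: step 11

Remark: the 5-iodoindole is chosen over the 5-bromoindole so that both palladium couplings run at or near room temperature; 4-iodophenylhydrazine hydrochloride, (E)-3-methylpent-2-en-4-yn-1-ol and dimethyl methylmalonate are taken to be commercial.

Step 1
Reactants: 1 methyl 3,3-dimethylpent-4-enoate
Product: 2 3,3-dimethylpent-4-enal
Conditions: DIBAL-H, CH2Cl2, −78 °C
Reagents that add atoms: none
Why: Partial ester reduction with DIBAL-H stops at the aluminium hemiacetal at −78 °C and gives the aldehyde that a Fischer indolisation needs, since the ester itself cannot form a hydrazone.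

Step 2
Reactants: 3 4-iodophenylhydrazine hydrochloride; 2 3,3-dimethylpent-4-enal
Product: 5 5-iodo-3-(2-methylbut-3-en-2-yl)-1H-indole, via arylhydrazone 4 (not isolated)
Conditions: AcOH, 80 °C
Reagents that add atoms: none
Why: Fischer indole synthesis: the hydrazone can tautomerise only towards the CH2 group (the next carbon is quaternary), so the [3,3] shift, cyclisation and loss of ammonia should place the 1,1-dimethylallyl group at C3 and the para iodine at C5.

Step 3
Reactants: 5 5-iodo-3-(2-methylbut-3-en-2-yl)-1H-indole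
Product: 6 5-iodo-3-(2-methylbut-3-en-2-yl)-1-(triisopropylsilyl)-1H-indole
Conditions: NaH, TIPSCl, THF, 0 to 23 °C
Reagents that add atoms: triisopropylsilyl chloride, CC(C)[Si](Cl)(C(C)C)C(C)C
Why: N-Silylation of the sodium indolide masks the acidic N–H for the later enolate, hydride and chromium steps, and the bulky TIPS group shields C2 from metalation.

Step 4
Reactants: 7 (E)-3-methylpent-2-en-4-yn-1-ol
Product: 8 [(2R,3R)-3-ethynyl-3-methyloxiran-2-yl]methanol
Conditions: Ti(OiPr)4 (10 mol %), D-(−)-diethyl tartrate (12 mol %), t-BuOOH, 4 Å MS, CH2Cl2, −20 °C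
Reagents that add atoms: tert-butyl hydroperoxide, CC(C)(C)OO
Why: Katsuki–Sharpless asymmetric epoxidation of a trisubstituted allylic alcohol: the D-(−)-tartrate titanium catalyst should deliver oxygen to one alkene face, setting C3 as R and, through the E geometry, C2 as R, while the alkyne stays untouched.

Step 5
Reactants: 8 [(2R,3R)-3-ethynyl-3-methyloxiran-2-yl]methanol
Product: 9 (3S)-3-methylpent-4-yne-1,3-diol
Conditions: Red-Al (1.3 equiv), THF, −20 to 0 °C
Reagents that add atoms: none
Why: Hydroxyl-directed reductive opening of a 2,3-epoxy alcohol: the alkoxide-bound aluminium hydride is delivered intramolecularly to C2, so the 1,3-diol should form with the C3–O bond and its configuration intact (the descriptor becomes S only through the CIP ranking).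

Step 6
Reactants: 9 (3S)-3-methylpent-4-yne-1,3-diol
Product: 10 (3S)-3-hydroxy-3-methylpent-4-yn-1-yl 4-methylbenzenesulfonate
Conditions: TsCl, Et3N, DMAP (cat.), CH2Cl2, 0 °C
Reagents that add atoms: 4-methylbenzenesulfonyl chloride, Cc1ccc(S(=O)(=O)Cl)cc1
Why: Selective tosylation of the primary hydroxyl group; the tertiary propargylic alcohol is too hindered to be sulfonylated at 0 °C.

Step 7
Reactants: 10 (3S)-3-hydroxy-3-methylpent-4-yn-1-yl 4-methylbenzenesulfonate; 11 dimethyl methylmalonate
Product: 13 methyl (3RS,6S)-6-ethynyl-3,6-dimethyl-2-oxooxane-3-carboxylate, via hydroxy diester 12 (not isolated)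
Conditions: NaH, excess 11, DMF, 0 °C; then 10, NaI (cat.), 50 °C; then NaOMe (cat.), 23 °C
Reagents that add atoms: none
Why: Malonic ester alkylation (SN2 at the primary tosylate) followed by base-mediated lactonisation of the tertiary alkoxide onto one of the geminal esters; the carbinol centre is not involved, and C3 forms as both epimers, which is immaterial because it becomes sp2 in step 11.

Step 8
Reactants: 13 methyl (3RS,6S)-6-ethynyl-3,6-dimethyl-2-oxooxane-3-carboxylate
Product: 14 (3RS,6S)-6-ethynyl-3,6-dimethyloxan-2-one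
Conditions: LiCl, H2O, DMSO, 130 °C
Reagents that add atoms: none
Why: Krapcho dealkoxycarbonylation: chloride demethylates the activated ester and the carboxylate loses CO2 to the lactone enolate, which water protonates; the terminal alkyne and the tertiary lactone should tolerate these neutral conditions.

Step 9
Reactants: 14 (3RS,6S)-6-ethynyl-3,6-dimethyloxan-2-one; 6 5-iodo-3-(2-methylbut-3-en-2-yl)-1-(triisopropylsilyl)-1H-indole
Product: 15 (3RS,6S)-3,6-dimethyl-6-{[3-(2-methylbut-3-en-2-yl)-1-(triisopropylsilyl)-1H-indol-5-yl]ethynyl}oxan-2-one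
Conditions: Pd(PPh3)2Cl2 (3 mol %), CuI (5 mol %), Et3N, THF, 23 °C
Reagents that add atoms: none
Why: Sonogashira coupling of the terminal alkyne with the aryl iodide at room temperature, mild enough for a tertiary propargylic ester, attaches the indole to the future migrating alkene.

Step 10
Reactants: 15 (3RS,6S)-3,6-dimethyl-6-{[3-(2-methylbut-3-en-2-yl)-1-(triisopropylsilyl)-1H-indol-5-yl]ethynyl}oxan-2-one
Product: 16 (3RS,6S)-3,6-dimethyl-6-{(Z)-2-[3-(2-methylbut-3-en-2-yl)-1-(triisopropylsilyl)-1H-indol-5-yl]ethenyl}oxan-2-one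
Conditions: H2 (1 atm), Lindlar catalyst, quinoline, EtOAc, 23 °C
Reagents that add atoms: none
Why: Lindlar semi-hydrogenation adds hydrogen syn to the adsorbed alkyne and should give the Z styrene that the boat requires; quinoline poisoning and one equivalent of hydrogen are meant to spare the hindered 1,1-dimethylallyl vinyl group.

Step 11
Reactants: 16 (3RS,6S)-3,6-dimethyl-6-{(Z)-2-[3-(2-methylbut-3-en-2-yl)-1-(triisopropylsilyl)-1H-indol-5-yl]ethenyl}oxan-2-one
Product: 18 tert-butyldimethylsilyl (1R,2S)-1,4-dimethyl-2-[3-(2-methylbut-3-en-2-yl)-1-(triisopropylsilyl)-1H-indol-5-yl]cyclohex-3-ene-1-carboxylate, via silyl ketene acetal 17 (not isolated)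
Conditions: LDA, THF, −78 °C; TBSCl, DMPU, −78 to 23 °C; then PhMe, 110 °C; crude 18 is taken on
Reagents that add atoms: tert-butyldimethylsilyl chloride, CC(C)(C)[Si](C)(C)Cl
Why: Enolisation of the lactone and O-silylation give the ring-locked ketene acetal 17, whose C3 then bonds to the styrenyl terminus while the tertiary allylic C6–O bond breaks in a concerted suprafacial [3,3] shift, the Ireland–Claisen rearrangement of a lactone silyl ketene acetal. The carbocycle closes pericyclically through a bridged, bicyclo[2.2.2]-like boat (formally a 6-exo attack of the ketene acetal carbon on the alkene terminus across the oxane ring), the only geometry the two-carbon tether allows, and the oxane opens to the silyl ester as the C4=C5 alkene appears. The quaternary centre C1 is fixed by the (6S) carbinol carbon, because the alkenyl arm can reach only one face of the endocyclic ketene acetal, whose geometry the ring locks. The methine centre C6 follows from the Z alkene in that boat, which turns the aryl group towards the ethano bridge and hence trans to the carboxyl and cis to the methyl group. The step needs the [3,3] shift to outrun ionisation of the electron-rich tertiary allylic ester and to transfer chirality completely; the neutral TBS ketene acetal in non-polar toluene, the single enforced boat and the stereodefined Z alkene from step 10 are what secure this.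

Step 12
Reactants: 18 tert-butyldimethylsilyl (1R,2S)-1,4-dimethyl-2-[3-(2-methylbut-3-en-2-yl)-1-(triisopropylsilyl)-1H-indol-5-yl]cyclohex-3-ene-1-carboxylate
Product: 19 {(1R,2S)-1,4-dimethyl-2-[3-(2-methylbut-3-en-2-yl)-1-(triisopropylsilyl)-1H-indol-5-yl]cyclohex-3-en-1-yl}methanol
Conditions: LiAlH4, THF, 0 to 50 °C
Reagents that add atoms: none
Why: Hydride reduction of the hindered silyl ester should give the neopentyl alcohol directly, without a separate hydrolysis and without touching either stereocentre.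

Step 13
Reactants: 19 {(1R,2S)-1,4-dimethyl-2-[3-(2-methylbut-3-en-2-yl)-1-(triisopropylsilyl)-1H-indol-5-yl]cyclohex-3-en-1-yl}methanol
Product: 20 (1R,2S)-1,4-dimethyl-2-[3-(2-methylbut-3-en-2-yl)-1-(triisopropylsilyl)-1H-indol-5-yl]cyclohex-3-ene-1-carbaldehyde
Conditions: Dess–Martin periodinane, CH2Cl2, 23 °C
Reagents that add atoms: none
Why: Dess–Martin oxidation of the primary alcohol stops at the aldehyde, which is α-quaternary and therefore cannot epimerise.

Step 14
Reactants: 20 (1R,2S)-1,4-dimethyl-2-[3-(2-methylbut-3-en-2-yl)-1-(triisopropylsilyl)-1H-indol-5-yl]cyclohex-3-ene-1-carbaldehyde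
Product: 21 2-[(E)-2-{(1S,2R)-1,4-dimethyl-2-[3-(2-methylbut-3-en-2-yl)-1-(triisopropylsilyl)-1H-indol-5-yl]cyclohex-3-en-1-yl}ethenyl]-4,4,5,5-tetramethyl-1,3,2-dioxaborolane
Conditions: CrCl2 (8 equiv), Cl2CHBpin, LiI, THF, 23 °C
Reagents that add atoms: 2-(dichloromethyl)-4,4,5,5-tetramethyl-1,3,2-dioxaborolane, ClC(Cl)B1OC(C)(C)C(C)(C)O1
Why: Takai–Utimoto borylative olefination: the geminal dichromium species formed from the diiodomethylboronate made in the flask adds to the aldehyde and eliminates to the (E)-alkenylboronate, a reaction type that accepts hindered aldehydes.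

Step 15
Reactants: 21 2-[(E)-2-{(1S,2R)-1,4-dimethyl-2-[3-(2-methylbut-3-en-2-yl)-1-(triisopropylsilyl)-1H-indol-5-yl]cyclohex-3-en-1-yl}ethenyl]-4,4,5,5-tetramethyl-1,3,2-dioxaborolane; 6 5-iodo-3-(2-methylbut-3-en-2-yl)-1-(triisopropylsilyl)-1H-indole
Product: 22 5-[(E)-2-{(1S,2R)-1,4-dimethyl-2-[3-(2-methylbut-3-en-2-yl)-1-(triisopropylsilyl)-1H-indol-5-yl]cyclohex-3-en-1-yl}ethenyl]-3-(2-methylbut-3-en-2-yl)-1-(triisopropylsilyl)-1H-indole
Conditions: Pd(dppf)Cl2 (5 mol %), K3PO4, THF/H2O, 50 °C
Reagents that add atoms: none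
Why: Suzuki–Miyaura coupling of the (E)-alkenylboronate with the aryl iodide proceeds with retention of alkene geometry and should outpace Heck reaction of the hindered terminal alkenes, completing the E styryl link.

Step 16
Reactants: 22 5-[(E)-2-{(1S,2R)-1,4-dimethyl-2-[3-(2-methylbut-3-en-2-yl)-1-(triisopropylsilyl)-1H-indol-5-yl]cyclohex-3-en-1-yl}ethenyl]-3-(2-methylbut-3-en-2-yl)-1-(triisopropylsilyl)-1H-indole
Product: 23 5-[(E)-2-{(1S,2R)-1,4-dimethyl-2-[3-(2-methylbut-3-en-2-yl)-1H-indol-5-yl]cyclohex-3-en-1-yl}ethenyl]-3-(2-methylbut-3-en-2-yl)-1H-indole (EANPDB:ANNO_00013)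
Conditions: TBAF, THF, 0 to 23 °C
Reagents that add atoms: none
Why: Fluoride-mediated N-desilylation removes both TIPS groups, the only protecting groups in the route, and should release the target.

Compound list
1 | methyl 3,3-dimethylpent-4-enoate | COC(=O)CC(C)(C)C=C | starting material
2 | 3,3-dimethylpent-4-enal | O=CCC(C)(C)C=C | intermediate
3 | 4-iodophenylhydrazine hydrochloride | Cl.NNc1ccc(I)cc1 | starting material
4 | 1-(3,3-dimethylpent-4-en-1-ylidene)-2-(4-iodophenyl)hydrazine | C=CC(C)(C)CC=NNc1ccc(I)cc1 | intermediate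
5 | 5-iodo-3-(2-methylbut-3-en-2-yl)-1H-indole | C=CC(C)(C)c1c[nH]c2ccc(I)cc12 | intermediate
6 | 5-iodo-3-(2-methylbut-3-en-2-yl)-1-(triisopropylsilyl)-1H-indole | C=CC(C)(C)c1cn([Si](C(C)C)(C(C)C)C(C)C)c2ccc(I)cc12 | intermediate
7 | (E)-3-methylpent-2-en-4-yn-1-ol | C#C/C(C)=C/CO | starting material
8 | [(2R,3R)-3-ethynyl-3-methyloxiran-2-yl]methanol | C#C[C@@]1(C)O[C@@H]1CO | intermediate
9 | (3S)-3-methylpent-4-yne-1,3-diol | C#C[C@@](C)(O)CCO | intermediate
10 | (3S)-3-hydroxy-3-methylpent-4-yn-1-yl 4-methylbenzenesulfonate | C#C[C@@](C)(O)CCOS(=O)(=O)c1ccc(C)cc1 | intermediate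
11 | dimethyl methylmalonate (dimethyl 2-methylpropanedioate) | COC(=O)C(C)C(=O)OC | starting material
12 | dimethyl 2-[(3S)-3-hydroxy-3-methylpent-4-yn-1-yl]-2-methylpropanedioate | C#C[C@@](C)(O)CCC(C)(C(=O)OC)C(=O)OC | intermediate
13 | methyl (3RS,6S)-6-ethynyl-3,6-dimethyl-2-oxooxane-3-carboxylate | C#C[C@]1(C)CCC(C)(C(=O)OC)C(=O)O1 | intermediate
14 | (3RS,6S)-6-ethynyl-3,6-dimethyloxan-2-one | C#C[C@]1(C)CCC(C)C(=O)O1 | intermediate
15 | (3RS,6S)-3,6-dimethyl-6-{[3-(2-methylbut-3-en-2-yl)-1-(triisopropylsilyl)-1H-indol-5-yl]ethynyl}oxan-2-one | CC1CC[C@@](C)(C#Cc2ccc3n([Si](C(C)C)(C(C)C)C(C)C)cc(C(C)(C)C=C)c3c2)OC1=O | intermediate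
16 | (3RS,6S)-3,6-dimethyl-6-{(Z)-2-[3-(2-methylbut-3-en-2-yl)-1-(triisopropylsilyl)-1H-indol-5-yl]ethenyl}oxan-2-one | CC1CC[C@@](C)(/C=C\c2ccc3n([Si](C(C)C)(C(C)C)C(C)C)cc(C(C)(C)C=C)c3c2)OC1=O | intermediate
17 | tert-butyl({(2S)-2,5-dimethyl-2-[(Z)-2-[3-(2-methylbut-3-en-2-yl)-1-(triisopropylsilyl)-1H-indol-5-yl]ethenyl]-3,4-dihydro-2H-pyran-6-yl}oxy)dimethylsilane | CC(C)(C)[Si](C)(C)OC1=C(C)CC[C@@](C)(/C=C\c2ccc3n([Si](C(C)C)(C(C)C)C(C)C)cc(C(C)(C)C=C)c3c2)O1 | intermediate
18 | tert-butyldimethylsilyl (1R,2S)-1,4-dimethyl-2-[3-(2-methylbut-3-en-2-yl)-1-(triisopropylsilyl)-1H-indol-5-yl]cyclohex-3-ene-1-carboxylate (aryl trans to carboxyl) | CC(C)(C)[Si](C)(C)OC(=O)[C@]1(C)CCC(C)=C[C@H]1c1ccc2n([Si](C(C)C)(C(C)C)C(C)C)cc(C(C)(C)C=C)c2c1 | intermediate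
19 | {(1R,2S)-1,4-dimethyl-2-[3-(2-methylbut-3-en-2-yl)-1-(triisopropylsilyl)-1H-indol-5-yl]cyclohex-3-en-1-yl}methanol | OC[C@]1(C)CCC(C)=C[C@H]1c1ccc2n([Si](C(C)C)(C(C)C)C(C)C)cc(C(C)(C)C=C)c2c1 | intermediate
20 | (1R,2S)-1,4-dimethyl-2-[3-(2-methylbut-3-en-2-yl)-1-(triisopropylsilyl)-1H-indol-5-yl]cyclohex-3-ene-1-carbaldehyde | O=C[C@]1(C)CCC(C)=C[C@H]1c1ccc2n([Si](C(C)C)(C(C)C)C(C)C)cc(C(C)(C)C=C)c2c1 | intermediate
21 | 2-[(E)-2-{(1S,2R)-1,4-dimethyl-2-[3-(2-methylbut-3-en-2-yl)-1-(triisopropylsilyl)-1H-indol-5-yl]cyclohex-3-en-1-yl}ethenyl]-4,4,5,5-tetramethyl-1,3,2-dioxaborolane | CC1(C)OB(/C=C/[C@]2(C)CCC(C)=C[C@H]2c2ccc3n([Si](C(C)C)(C(C)C)C(C)C)cc(C(C)(C)C=C)c3c2)OC1(C)C | intermediate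
22 | 5-[(E)-2-{(1S,2R)-1,4-dimethyl-2-[3-(2-methylbut-3-en-2-yl)-1-(triisopropylsilyl)-1H-indol-5-yl]cyclohex-3-en-1-yl}ethenyl]-3-(2-methylbut-3-en-2-yl)-1-(triisopropylsilyl)-1H-indole | C=CC(C)(C)c1cn([Si](C(C)C)(C(C)C)C(C)C)c2ccc(/C=C/[C@]3(C)CCC(C)=C[C@H]3c3ccc4n([Si](C(C)C)(C(C)C)C(C)C)cc(C(C)(C)C=C)c4c3)cc12 | intermediate
23 | 5-[(E)-2-{(1S,2R)-1,4-dimethyl-2-[3-(2-methylbut-3-en-2-yl)-1H-indol-5-yl]cyclohex-3-en-1-yl}ethenyl]-3-(2-methylbut-3-en-2-yl)-1H-indole | C=CC(C)(C)c1c[nH]c2ccc(/C=C/[C@]3(C)CCC(C)=C[C@H]3c3ccc4[nH]cc(C(C)(C)C=C)c4c3)cc12 | target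

Total step count: 16. Longest linear sequence: 13 steps (from 7 to 23, steps 4 to 16); the indole branch (steps 1 to 3) joins at steps 9 and 15.

Steps most likely to fail

1. Step 11 (key step). The rearrangement may be outrun by ionisation of the electron-rich tertiary allylic C–O bond, with elimination and loss of stereochemical information, or it may stall because the aryl group has to turn inward in the boat. The fallback replaces the sigmatropic shift by a cycloaddition; it sets out from iodide 6 and returns at aldehyde 20, so steps 12 and 13 are also skipped. A Heck reaction of 6 with isoprene (Pd(OAc)2, P(o-tol)3, Et3N, MeCN, 70 °C) would give 5-[(1E)-3-methylbuta-1,3-dien-1-yl]-3-(2-methylbut-3-en-2-yl)-1-(triisopropylsilyl)-1H-indole F1. An enantioselective Diels–Alder reaction of F1 with 2-methylacrolein under a chiral cationic oxazaborolidine Lewis acid (CH2Cl2, −78 °C) would then give 20 directly. Both diene substituents direct the regiochemistry to this skeleton. The relative configuration relies on the exo mode (formyl away from the aryl group) that α-methylacrolein commonly adopts under such catalysts; any endo isomer would have to be separated.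

2. Step 10. Over-hydrogenation of the hindered vinyl group or of the new styrene, and Z-to-E isomerisation on the catalyst surface, would erode the geometry on which step 11 depends. The fallback builds the Z alkene by cross-coupling instead of hydrogenation; it sets out from alkyne 14 and iodide 6 and returns at 16. Rhodium-catalysed trans-hydroboration of the terminal alkyne of 14 with pinacolborane ([Rh(cod)Cl]2, P(i-Pr)3, Et3N, cyclohexane, 23 °C) would give (3RS,6S)-3,6-dimethyl-6-[(Z)-2-(4,4,5,5-tetramethyl-1,3,2-dioxaborolan-2-yl)ethenyl]oxan-2-one F2. A Suzuki–Miyaura coupling of F2 with 6 (Pd(dppf)Cl2, aq. K3PO4, THF, 23 °C) would then attach the aryl group with retention of geometry and give 16, so step 9 is skipped as well.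

3. Step 5. Hydride may be delivered in the SN2′ sense to the alkynyl epoxide (allene formation), or the alkyne may undergo trans-hydroalumination once the propargylic alkoxide has formed. The fallback removes the C2 oxygen by electron transfer instead of aluminium hydride; it sets out from 8 and returns at 9. Oxidation of 8 (TEMPO, NaOCl, NaClO2, pH 7 buffer, MeCN) would give (2S,3R)-3-ethynyl-3-methyloxirane-2-carboxylic acid F3, and esterification (MeI, K2CO3, DMF) would give methyl (2S,3R)-3-ethynyl-3-methyloxirane-2-carboxylate F4. Samarium diiodide (THF/MeOH, −78 °C) would cleave the Cα–O bond of the glycidic ester to give methyl (3S)-3-hydroxy-3-methylpent-4-ynoate F5, and LiBH4 (THF, 0 °C) would reduce F5 to diol 9.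

Further compounds
F1 | step 11 | 5-[(1E)-3-methylbuta-1,3-dien-1-yl]-3-(2-methylbut-3-en-2-yl)-1-(triisopropylsilyl)-1H-indole | C=CC(C)(C)c1cn([Si](C(C)C)(C(C)C)C(C)C)c2ccc(/C=C/C(C)=C)cc12
F2 | step 10 | (3RS,6S)-3,6-dimethyl-6-[(Z)-2-(4,4,5,5-tetramethyl-1,3,2-dioxaborolan-2-yl)ethenyl]oxan-2-one | CC1CC[C@@](C)(/C=C\B2OC(C)(C)C(C)(C)O2)OC1=O
F3 | step 5 | (2S,3R)-3-ethynyl-3-methyloxirane-2-carboxylic acid | C#C[C@@]1(C)O[C@@H]1C(=O)O
F4 | step 5 | methyl (2S,3R)-3-ethynyl-3-methyloxirane-2-carboxylate | C#C[C@@]1(C)O[C@@H]1C(=O)OC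
F5 | step 5 | methyl (3S)-3-hydroxy-3-methylpent-4-ynoate | C#C[C@@](C)(O)CC(=O)OC
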